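Ring A is disconnected at its only alkene, C1=C10, which lies between the quaternary C9 and the C5 methine bearing the C4 gem-dimethyl carbon. Both alkene carbons are traced back to carbonyl carbons, so a single titanium-mediated reductive coupling of a C10 ketone with a C1 aldehyde forms the C1–C10 bond, closes ring A and fixes the position of the double bond. The precursor is a pulegone-derived ring B cyclohexanone that already holds C5, C8 and C9 in their final configurations, the silyl-protected C11–C15 chain with C13 set, and a C4 arm ending in the C1 aldehyde. The acetylated glycerol ester is added last.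

Key step: step 11

Remark: the target is taken exactly as drawn, (5S,8R,9R,13R) with the C8 and C9 methyl groups trans and a (2S)-glycerol centre; halimane numbering is used for positions in the text.

Step 1
Reactants: 1 (R)-pulegone; 2 allyltrimethylsilane
Product: 4 (5R)-5-methyl-2-(2-methylpent-4-en-2-yl)cyclohexan-1-one as an epimer mixture at the arm-bearing carbon (halimane C5), via trichlorotitanium enolate 3 (not isolated)
Conditions: TiCl4, CH2Cl2, −78 °C; aq. NH4Cl
Reagents that add atoms: none
Why: Hosomi–Sakurai conjugate allylation, in which TiCl4 activates the s-cis enone and the allylsilane adds to the isopropylidene β-carbon to create the quaternary C4; the titanium enolate is protonated on work-up, so C5 forms as a mixture that step 3 corrects, while C8 comes unchanged from pulegone.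

Step 2
Reactants: 4 (5R)-5-methyl-2-(2-methylpent-4-en-2-yl)cyclohexan-1-one
Product: 6 (3R)-2,3-dimethyl-6-(2-methylpent-4-en-2-yl)cyclohexan-1-one as a mixture of epimers at C2 and C6 (halimane C9 and C5), via lithium enolate 5 (not isolated)
Conditions: LiN(iPr)2, THF, −78 °C; MeI, −78 → 0 °C
Reagents that add atoms: iodomethane CI
Why: Kinetic enolate alkylation, in which the amide base removes a proton from the C9 methylene and not from the C5 methine shielded by the quaternary C4 (as in menthone-type ketones), and iodomethane C-alkylates the enolate; the C9 configuration formed here is irrelevant because C9 becomes planar again in step 8.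

Step 3
Reactants: 6 (3R)-2,3-dimethyl-6-(2-methylpent-4-en-2-yl)cyclohexan-1-one (epimer mixture)
Product: 7 (2S,3R,6S)-2,3-dimethyl-6-(2-methylpent-4-en-2-yl)cyclohexan-1-one
Conditions: NaOMe (cat.), MeOH, 50 °C
Reagents that add atoms: none
Why: Base-catalysed epimerisation through the enolates should bring both enolisable centres to the all-equatorial arrangement, which fixes C5 trans to the C8 methyl (5S) and leaves an axial C9–H for the next deprotonation; C8 is not enolisable and is untouched.

Step 4
Reactants: 8 methyl hydrogen (R)-3-methylglutarate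
Product: 9 methyl (R)-5-hydroxy-3-methylpentanoate
Conditions: BH3·SMe2, THF, 0 °C → rt; MeOH
Reagents that add atoms: none
Why: Chemoselective borane reduction, in which the free acid is reduced through its acyloxyborane much faster than the methyl ester, so only the future C11 terminus becomes CH2OH and the C13 stereocentre is untouched.

Step 5
Reactants: 9 methyl (R)-5-hydroxy-3-methylpentanoate
Product: 10 methyl (S)-5-iodo-3-methylpentanoate
Conditions: I2, PPh3, imidazole, CH2Cl2, 0 °C → rt
Reagents that add atoms: iodine II
Why: Appel-type iodination by SN2 displacement of the oxyphosphonium group at the primary carbon, remote from the stereocentre; it is done before the ester is reduced, so the two chain ends stay differentiated (the corresponding 1,5-diol would be achiral) and the hydroxy ester cannot lactonise.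

Step 6
Reactants: 10 methyl (S)-5-iodo-3-methylpentanoate
Product: 11 (S)-5-iodo-3-methylpentan-1-ol
Conditions: iBu2AlH, CH2Cl2, −78 → −20 °C; aq. KNaC4H4O6
Reagents that add atoms: none
Why: Hydride reduction of the ester to the primary alcohol; a primary alkyl iodide is inert to this aluminium hydride at low temperature.

Step 7
Reactants: 11 (S)-5-iodo-3-methylpentan-1-ol
Product: 12 (S)-tert-butyl[(5-iodo-3-methylpentyl)oxy]dimethylsilane
Conditions: TBSCl, imidazole, CH2Cl2, 0 °C → rt
Reagents that add atoms: tert-butyldimethylsilyl chloride CC(C)(C)[Si](C)(C)Cl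
Why: Standard silylation of a primary alcohol, carried out at once so that the iodo alcohol cannot cyclise; the silyl ether masks C15 through the enolate, borane and titanium chemistry that follows.

Step 8
Reactants: 7 (2S,3R,6S)-2,3-dimethyl-6-(2-methylpent-4-en-2-yl)cyclohexan-1-one; 12 (S)-tert-butyl[(5-iodo-3-methylpentyl)oxy]dimethylsilane
Product: 14 (2R,3R,6S)-2-[(3R)-5-{[tert-butyl(dimethyl)silyl]oxy}-3-methylpentyl]-2,3-dimethyl-6-(2-methylpent-4-en-2-yl)cyclohexan-1-one, via lithium enolate 13 (not isolated)
Conditions: LiN(iPr)2, THF, −78 → 0 °C; 12, DMPU, 0 °C → rt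
Reagents that add atoms: none
Why: Alkylation of a tetrasubstituted lithium enolate with a primary iodide, in which deprotonation should occur at C9 and not at the hindered C5 methine, and, because the equatorial C5 tert-alkyl group locks the enolate half-chair with the C8 methyl pseudo-equatorial, the iodide should enter along the axial trajectory anti to the axial C8–H, placing C11 axial and cis to the C8 methyl and leaving the C20 methyl trans to it (9R), as expected from the axial entry seen with conformationally fixed 1-alkyl-trans-2-decalone enolates that lack an angular group.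

Step 9
Reactants: 14 (2R,3R,6S)-2-[(3R)-5-{[tert-butyl(dimethyl)silyl]oxy}-3-methylpentyl]-2,3-dimethyl-6-(2-methylpent-4-en-2-yl)cyclohexan-1-one
Product: 16 (2R,3R,6S)-2-[(3R)-5-{[tert-butyl(dimethyl)silyl]oxy}-3-methylpentyl]-6-(5-hydroxy-2-methylpentan-2-yl)-2,3-dimethylcyclohexan-1-one, via B-alkyl-9-BBN adduct 15 (not isolated)
Conditions: 9-BBN, THF, 0 °C → rt; H2O2, aq. NaOAc, 0 °C → rt
Reagents that add atoms: hydrogen peroxide OO
Why: Hydroboration–oxidation, in which 9-BBN adds anti-Markovnikov to the unhindered terminal vinyl group and leaves the C10 ketone, buried between the quaternary C9 and the C5 methine, untouched, and acetate-buffered peroxide replaces boron by hydroxyl without exposing the epimerisable C5–H to strong base.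

Step 10
Reactants: 16 (2R,3R,6S)-2-[(3R)-5-{[tert-butyl(dimethyl)silyl]oxy}-3-methylpentyl]-6-(5-hydroxy-2-methylpentan-2-yl)-2,3-dimethylcyclohexan-1-one
Product: 17 4-{(1S,3R,4R)-3-[(3R)-5-{[tert-butyl(dimethyl)silyl]oxy}-3-methylpentyl]-3,4-dimethyl-2-oxocyclohexyl}-4-methylpentanal
Conditions: Dess–Martin periodinane, CH2Cl2, 0 °C → rt
Reagents that add atoms: none
Why: Dess–Martin oxidation of the primary alcohol to the C1 aldehyde under non-basic conditions that should not epimerise C5; the silyl ether and the ketone are inert.

Step 11
Reactants: 17 4-{(1S,3R,4R)-3-[(3R)-5-{[tert-butyl(dimethyl)silyl]oxy}-3-methylpentyl]-3,4-dimethyl-2-oxocyclohexyl}-4-methylpentanal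
Product: 19 (13R)-15-(tert-butyldimethylsilyloxy)halim-1(10)-ene, via titanium pinacolate 18 (not isolated)
Conditions: TiCl3(DME)1.5, Zn-Cu, DME, reflux; 17 added by syringe pump over ca. 30 h at high dilution, then further reflux
Reagents that add atoms: none
Why: McMurry carbonyl coupling, in which low-valent titanium made from TiCl3 and Zn-Cu transfers one electron to each carbonyl, the two ketyls combine to form the C1–C10 bond as a titanium-bound 1,2-diolate, and continued heating cleaves both C–O bonds on the metal to leave the C1=C10 double bond. The closest known reaction type is the intramolecular titanium-mediated keto aldehyde coupling to cycloalkenes, which tolerates ketones flanked by fully substituted carbons because the bond arises from ketyl coupling and not from addition of a bulky nucleophile. Ring A closes as a six-membered carbocycle by joining the chain terminus C1 to the ring B carbonyl carbon C10, a 6-exo-trig closure with respect to either C=O, with both carbons ending inside the ring. No stereocentre is created, and the alkene can only lie between the two former carbonyl carbons, so its place between the quaternary C9 and C5 is fixed by constitution. The selectivity needed is ring closure over intermolecular aldehyde coupling, secured by slow addition at high dilution and by the six-membered transition state. The medium is non-basic, so the C5 methine, the only enolisable centre, should keep its configuration, and a primary silyl ether should survive.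

Step 12
Reactants: 19 (13R)-15-(tert-butyldimethylsilyloxy)halim-1(10)-ene
Product: 20 (13R)-halim-1(10)-en-15-ol
Conditions: Bu4NF, THF, rt
Reagents that add atoms: none
Why: Fluoride-mediated desilylation driven by the strong Si–F bond; the trisubstituted alkene and all stereocentres are unaffected.

Step 13
Reactants: 20 (13R)-halim-1(10)-en-15-ol
Product: 22 (13R)-halim-1(10)-en-15-oic acid, via aldehyde 21 (not isolated)
Conditions: TEMPO (cat.), PhI(OAc)2, MeCN/H2O, rt
Reagents that add atoms: water O
Why: Oxoammonium-mediated oxidation takes the primary alcohol through the aldehyde and its hydrate to the acid under near-neutral conditions that leave the trisubstituted alkene alone; C13 is β to the carbonyl and cannot epimerise.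

Step 14
Reactants: 22 (13R)-halim-1(10)-en-15-oic acid; 23 (R)-solketal
Product: 24 [(4S)-2,2-dimethyl-1,3-dioxolan-4-yl]methyl (13R)-halim-1(10)-en-15-oate
Conditions: EDC·HCl, DMAP, CH2Cl2, 0 °C → rt
Reagents that add atoms: none
Why: Steglich esterification of the acid with the primary hydroxyl of the acetonide; the dioxolane stereocentre is not involved and becomes the (S)-configured glycerol C2 of the target.

Step 15
Reactants: 24 [(4S)-2,2-dimethyl-1,3-dioxolan-4-yl]methyl (13R)-halim-1(10)-en-15-oate
Product: 25 (2S)-2,3-dihydroxypropyl (13R)-halim-1(10)-en-15-oate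
Conditions: AcOH/H2O (4:1), 35 °C
Reagents that add atoms: none
Why: Mild acid-catalysed acetal hydrolysis, in which aqueous acetic acid removes the isopropylidene group but should be too weak to drive 1,2-acyl migration at a useful rate or to isomerise the C1=C10 alkene.

Step 16
Reactants: 25 (2S)-2,3-dihydroxypropyl (13R)-halim-1(10)-en-15-oate
Product: 26 (2S)-3-acetoxy-2-hydroxypropyl (13R)-halim-1(10)-en-15-oate (target)
Conditions: AcCl, 2,4,6-collidine, CH2Cl2, −78 °C
Reagents that add atoms: acetyl chloride CC(=O)Cl
Why: Kinetically selective acylation, in which acetyl chloride with a hindered pyridine base at low temperature should react with the primary hydroxyl far faster than with the secondary one, without touching the glycerol stereocentre.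

Compound list
1 | (R)-pulegone | C[C@@H]1CCC(=C(C)C)C(=O)C1 | starting material
2 | allyltrimethylsilane | C=CC[Si](C)(C)C | starting material
3 | trichlorotitanium enolate of the allyl adduct (C5=C10 enolate) | C[C@@H]1CCC(C(C)(C)CC=C)=C(O[Ti](Cl)(Cl)Cl)C1 | intermediate
4 | (5R)-5-methyl-2-(2-methylpent-4-en-2-yl)cyclohexan-1-one, epimer mixture at C2 | C[C@@H]1CCC(C(C)(C)CC=C)C(=O)C1 | intermediate
5 | lithium enolate of 4 on the methylene side (C9=C10) | C[C@@H]1CCC(C(C)(C)CC=C)C(O[Li])=C1 | intermediate
6 | (3R)-2,3-dimethyl-6-(2-methylpent-4-en-2-yl)cyclohexan-1-one, epimer mixture at C2 and C6 | C[C@@H]1CCC(C(C)(C)CC=C)C(=O)C1C | intermediate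
7 | (2S,3R,6S)-2,3-dimethyl-6-(2-methylpent-4-en-2-yl)cyclohexan-1-one (all-equatorial) | C[C@@H]1C(=O)[C@H](C(C)(C)CC=C)CC[C@H]1C | intermediate
8 | methyl hydrogen (R)-3-methylglutarate | COC(=O)C[C@H](C)CC(=O)O | starting material
9 | methyl (R)-5-hydroxy-3-methylpentanoate | COC(=O)C[C@H](C)CCO | intermediate
10 | methyl (S)-5-iodo-3-methylpentanoate | COC(=O)C[C@H](C)CCI | intermediate
11 | (S)-5-iodo-3-methylpentan-1-ol | OCC[C@H](C)CCI | intermediate
12 | (S)-tert-butyl[(5-iodo-3-methylpentyl)oxy]dimethylsilane | CC(C)(C)[Si](C)(C)OCC[C@H](C)CCI | intermediate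
13 | tetrasubstituted lithium enolate of 7 (C9=C10) | C=CCC(C)(C)[C@@H]1CC[C@@H](C)C(C)=C1O[Li] | intermediate
14 | (2R,3R,6S)-2-[(3R)-5-{[tert-butyl(dimethyl)silyl]oxy}-3-methylpentyl]-2,3-dimethyl-6-(2-methylpent-4-en-2-yl)cyclohexan-1-one | CC(C)(C)[Si](C)(C)OCC[C@H](C)CC[C@@]1(C)C(=O)[C@H](C(C)(C)CC=C)CC[C@H]1C | intermediate
15 | B-alkyl-9-borabicyclo[3.3.1]nonane adduct of 14 (boron on the terminal carbon) | CC(C)(C)[Si](C)(C)OCC[C@H](C)CC[C@@]1(C)C(=O)[C@H](C(C)(C)CCCB2C3CCCC2CCC3)CC[C@H]1C | intermediate
16 | (2R,3R,6S)-2-[(3R)-5-{[tert-butyl(dimethyl)silyl]oxy}-3-methylpentyl]-6-(5-hydroxy-2-methylpentan-2-yl)-2,3-dimethylcyclohexan-1-one | CC(C)(C)[Si](C)(C)OCC[C@H](C)CC[C@@]1(C)C(=O)[C@H](C(C)(C)CCCO)CC[C@H]1C | intermediate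
17 | 4-{(1S,3R,4R)-3-[(3R)-5-{[tert-butyl(dimethyl)silyl]oxy}-3-methylpentyl]-3,4-dimethyl-2-oxocyclohexyl}-4-methylpentanal (ring B keto aldehyde) | CC(C)(C)[Si](C)(C)OCC[C@H](C)CC[C@@]1(C)C(=O)[C@H](C(C)(C)CCC=O)CC[C@H]1C | intermediate
18 | titanium-bound 1,10-diolate (pinacolate), metal drawn with its two oxygen ligands only, C1 and C10 unspecified | CC(C)(C)[Si](C)(C)OCC[C@H](C)CC[C@@]1(C)C23O[Ti]OC3CCC(C)(C)[C@@H]2CC[C@H]1C | intermediate
19 | (13R)-15-(tert-butyldimethylsilyloxy)halim-1(10)-ene, i.e. tert-butyldimethyl{[(3R)-3-methyl-5-[(1R,2R,4aS)-1,2,5,5-tetramethyl-1,2,3,4,4a,5,6,7-octahydronaphthalen-1-yl]pentyl]oxy}silane | CC(C)(C)[Si](C)(C)OCC[C@H](C)CC[C@@]1(C)C2=CCCC(C)(C)[C@@H]2CC[C@H]1C | intermediate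
20 | (13R)-halim-1(10)-en-15-ol | OCC[C@H](C)CC[C@@]1(C)C2=CCCC(C)(C)[C@@H]2CC[C@H]1C | intermediate
21 | (13R)-halim-1(10)-en-15-al | O=CC[C@H](C)CC[C@@]1(C)C2=CCCC(C)(C)[C@@H]2CC[C@H]1C | intermediate
22 | (13R)-halim-1(10)-en-15-oic acid | OC(=O)C[C@H](C)CC[C@@]1(C)C2=CCCC(C)(C)[C@@H]2CC[C@H]1C | intermediate
23 | (R)-solketal | CC1(C)OC[C@@H](CO)O1 | starting material
24 | [(4S)-2,2-dimethyl-1,3-dioxolan-4-yl]methyl (13R)-halim-1(10)-en-15-oate | CC1(C)OC[C@@H](COC(=O)C[C@H](C)CC[C@@]2(C)C3=CCCC(C)(C)[C@@H]3CC[C@H]2C)O1 | intermediate
25 | (2S)-2,3-dihydroxypropyl (13R)-halim-1(10)-en-15-oate | OC[C@H](O)COC(=O)C[C@H](C)CC[C@@]1(C)C2=CCCC(C)(C)[C@@H]2CC[C@H]1C | intermediate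
26 | (2S)-3-acetoxy-2-hydroxypropyl (13R)-halim-1(10)-en-15-oate | CC(=O)OC[C@H](O)COC(=O)C[C@H](C)CC[C@@]1(C)C2=CCCC(C)(C)[C@@H]2CC[C@H]1C | target

Total step count: 16. Longest linear sequence: 13 steps (steps 4–7, then 8–16, from the glutarate half-ester 8); from pulegone the sequence is 12 steps.

Steps most likely to fail

Step 11. The hindered C10 ketyl may fail to couple with the C1 ketyl, the diolate may resist deoxygenation, or intermolecular aldehyde coupling and simple carbonyl reduction may take over. The fallback sets out from 17 and forms the same C1=C10 bond by olefin metathesis instead of carbonyl coupling. Both carbonyls of 17 are methylenated with the Takai–Lombardo reagent (Zn, CH2Br2, TiCl4, THF/CH2Cl2), which tolerates hindered and enolisable ketones and is non-basic, to give the bis-methylene diene F3. Ring-closing metathesis with second-generation Grubbs catalyst RuCl2(=CHPh)(PCy3)(H2IMes) in toluene at 80 °C then expels ethylene and closes ring A, and the route is rejoined at 19.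

Step 8. The facial preference of the C9 enolate is the least secure stereochemical call: entry of the iodide anti to the C8 methyl (equatorial entry) may compete with or override axial entry and give the C9 epimer, and C-alkylation by a non-activated iodide at a tetrasubstituted enolate may be slow. The fallback sets out from 4 and reverses the order in which the two C9 substituents arrive. Kinetic deprotonation of 4 (LiN(iPr)2, THF, −78 °C) and alkylation with 12 in the presence of DMPU gives the C9-monoalkylated ketone F1 as an epimer mixture. NaOMe in MeOH equilibrates it to the all-equatorial isomer F2, and a second deprotonation followed by MeI introduces the methyl group last. For a given facial bias the two orders lead to opposite C9 epimers, so if the enolate proves to prefer attack anti to the C8 methyl, this sequence delivers the required configuration and comes back to the route at 14.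

Step 15. Acyl migration from the primary to the secondary hydroxyl, and onward, may occur during or after acetonide hydrolysis, which would scramble the ester position and erode the glycerol configuration; over-acetylation in step 16 is a related hazard. The fallback sets out from 22 and avoids any free 1,2-diol. Steglich esterification of 22 with (R)-glycidol (OC[C@@H]1CO1; EDC·HCl, DMAP, CH2Cl2) gives the (S)-glycidyl ester F4. Opening of the epoxide at its terminal carbon with acetic acid (AcOH, Et4NBr cat., 70 °C) installs the acetate and liberates the secondary hydroxyl in one operation without breaking a bond to the stereocentre, and the route is rejoined at 26.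

Further compounds
F1 | step 8 | (3R)-2-[(3R)-5-{[tert-butyl(dimethyl)silyl]oxy}-3-methylpentyl]-3-methyl-6-(2-methylpent-4-en-2-yl)cyclohexan-1-one, epimer mixture at C2 and C6 | CC(C)(C)[Si](C)(C)OCC[C@H](C)CCC1C(=O)C(C(C)(C)CC=C)CC[C@H]1C
F2 | step 8 | (2S,3R,6S)-2-[(3R)-5-{[tert-butyl(dimethyl)silyl]oxy}-3-methylpentyl]-3-methyl-6-(2-methylpent-4-en-2-yl)cyclohexan-1-one | CC(C)(C)[Si](C)(C)OCC[C@H](C)CC[C@@H]1C(=O)[C@H](C(C)(C)CC=C)CC[C@H]1C
F3 | step 11 | bis-methylene diene from 17 (C10 exocyclic methylene and terminal vinyl at C1) | CC(C)(C)[Si](C)(C)OCC[C@H](C)CC[C@@]1(C)C(=C)[C@H](C(C)(C)CCC=C)CC[C@H]1C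
F4 | step 15 | [(2S)-oxiran-2-yl]methyl (13R)-halim-1(10)-en-15-oate | C1O[C@@H]1COC(=O)C[C@H](C)CC[C@@]2(C)C3=CCCC(C)(C)[C@@H]3CC[C@H]2C
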